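## The problem

The target 13 is a flavanone, a 2-aryl chroman-4-one. Ring A carries methoxy at C5, a free hydroxyl at C6 and methoxy at C7; ring B is a 3,4-dimethoxyphenyl group; ring C holds the only stereocentre, C2, with S configuration. With no second stereocentre to relay from, C2 must be set by a reagent or catalyst, and ring C must then be completed without disturbing it. C2 is benzylic, bonded to the ring oxygen and beta to the C4 carbonyl. Once the ketone is present, base can open ring C by retro-oxa-Michael reaction to the achiral chalcone and return racemic material, so the ketone should appear late and never meet base. The C6 hydroxyl is para to O1 and flanked by two methoxy groups, which makes it an easily oxidised hydroquinone monoether. It must also be told apart from four methyl ethers, one of which (C5, peri to the carbonyl) is readily cleaved by Lewis acids, so a benzyl ether removed by neutral hydrogenolysis in the last step is the natural mask. Ring A is substituted everywhere except C8, so its pattern is better bought than built. The enabling feature is the O1–C8a bond: it links the secondary benzylic oxygen on C2 to ring A, and with bromine on C8a it can be made by palladium-catalysed aryl etherification, which makes and breaks no bond at C2.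

## Retrosynthesis

**13 from 12.** The last cut is the benzyl–oxygen bond at C6. A benzyl ether is the one mask that survives amide base, borane, carbonate at 70 °C and fluoride and still leaves under neutral conditions. A methyl or isopropyl ether would need a Lewis acid that would also strip the C5 methoxy group, and an aryl silyl ether would not survive the carbonate. Precursor 12 differs from the target only by this group. The forward hydrogenolysis must spare the aryl ketone and the cyclic benzylic ether at C2.

**12 from 11 from 10.** No skeletal bond is cut; the C4 ketone is taken back to the alcohol 11 and then to its silyl ether 10. With the ketone in place, the ring closure would have to be run on a beta-hydroxy ketone, which under carbonate undergoes retro-aldol cleavage or dehydration. After closure the ketone would make C2 base-labile. As a silyl ether, C4 is inert to every step up to and including the ring closure. The forward steps are fluoride cleavage and a non-basic oxidation in which both C4 epimers converge.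

**10 from 9.** The key cut is O1–C8a, giving the acyclic bromo alcohol 9. The neighbouring O1–C2 cut would mean a Mitsunobu closure with inversion at a carbon that ionises easily because of the dimethoxyphenyl group, or an oxa-Michael closure of a chalcone that needs an asymmetric catalyst and delivers the base-labile flavanone directly. The O1–C8a cut leaves every bond at C2 alone, so the configuration of 9 passes unchanged into 10. Precursor 9 has no ring C and only one stereocentre that matters. The forward reaction must form the C–O bond faster than the palladium alkoxide loses its beta-hydrogen.

**9 from 8.** The C1–H bond of the carbinol is cut: 9 comes from the aryl ketone 8 by oxazaborolidine-catalysed borane reduction. This is the only stereocontrolled step of the route. The ketone has an aryl group on one side and a methylene on the other, the pattern this catalyst discriminates best. Ketone 8 is racemic at the silyloxy carbon, so the catalyst must override that remote centre in both enantiomers. The product is then the pair of C3 epimers of 9, the (1S,3S) and (1S,3R) members, both of which serve.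

**8 from 7 from 4 and 5.** The C3–C4 bond (flavanone numbering) is cut by an aldol addition. The lithium enolate 6 of the acetophenone 5 adds to the aldehyde 4 to give 7, and silylation gives 8. A condensation to the chalcone would discard the C4 oxygen and require its reintroduction, whereas the addition delivers it with the carbon–carbon bond. The cut divides the molecule into ring A and ring B halves of similar size. The forward step is a kinetic addition to a hindered, non-enolisable aldehyde, worked up cold and silylated at once.

**4 from 2 from 1.** The formyl carbon is cut from ring A. Aldehyde 4 arises from 2 by deprotonation between bromine and methoxy to the aryllithium 3 and formylation. Compound 2 comes from the commercial phenol 1 by benzylation. The two open ring positions of 2 are equivalent by symmetry, so only one aldehyde can form. The bromine that directs the metalation is the one needed later at C8a. Ketone 5 is commercial.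

## Roads not taken

**Alternative 1:** ring A is made last.
- **Cut and key step:** the cut is C4a–C5. The (2S)-2-aryl-2,3-dihydropyran-4-one A2 carries at C6 a CH2–CO–CH(OBn)–CO2Me chain. With Mg(OMe)2 in methanol its extended enolate would attack the terminal ester through the ring alpha-carbon (the future C4a) in a Claisen-type condensation, and enolisation would aromatise the new ring to the 5,7-dihydroxy flavanone A1.
- **Merits:** it mirrors the polyketide origin of ring A, places the three oxygens unambiguously, needs no aryl halide and no palladium, and allows C2 to be set early by an enantioselective hetero-Diels–Alder reaction.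
- **Weak points:** A1 still needs two O-methylations to reach 12. These run under base with the C4 ketone present, the situation in which ring C opens and C2 is lost. The C5 hydroxyl, hydrogen-bonded to the carbonyl, is the slowest phenol to alkylate. The key step itself exposes a beta-alkoxy enone stereocentre to methoxide. The alpha-benzyloxy tricarbonyl chain of A2 costs more steps than the whole of ring A costs in the chosen plan.
- **Comparison:** the biomimetic closure is regiochemically self-proving, which the chosen plan cannot claim. The chosen plan sets against it a commercial ring A with all three oxygens already differentiated (1) and a sequence in which C2 never meets base while the ketone is present.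

**Alternative 2:** ring C is closed at C3–C4 by ring-closing metathesis.
- **Cut and key step:** the diene A4, the (S)-1-(3,4-dimethoxyphenyl)allyl ether of a 2-vinylphenol, would give the 2H-chromene A3 with second-generation Grubbs catalyst. The C3=C4 alkene would then be hydrated and oxidised to 12.
- **Merits:** the metathesis is neutral, tolerates every group present and, for 2H-chromenes, is at least as dependable as the aryl etherification chosen here. It needs no protecting group at C4.
- **Weak points:** the C4 oxygen is absent after the key step and must be introduced regioselectively on a styrene-type alkene, where hydroboration favours C3 and Wacker-type oxidation of an internal cyclic alkene is not reliably selective. A3 is a flav-3-ene, a class that ionises or ring-opens easily at C2, so the stereocentre is at risk in the steps that follow. A4 is an enantioenriched, doubly activated secondary allyl aryl ether of a hindered phenol; its formation competes with SN1 and SN2' pathways, and it can undergo thermal Claisen rearrangement.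
- **Comparison:** as a ring closure the metathesis is the safer reaction, and this is conceded. The chosen plan sets against it that the C4 oxygen arrives with the aldol bond and that the stereocentre comes from a ketone reduction with a well-understood model.

**Alternative 3:** O1–C2 and C3–C4 are cut together.
- **Cut and key step:** the salicylaldehyde A6, an orthoformate and a chiral Brønsted acid would generate a 4-methoxy ortho-quinone methide (an aryl-stabilised oxocarbenium ion). This would add 3,4-dimethoxystyrene A7 in an inverse-demand hetero-Diels–Alder reaction to give the cis-4-methoxyflavan A5.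
- **Merits:** it is the most convergent of the four plans, forming two bonds, ring C and the stereocentre in one operation from two simple partners. On paper it is shorter than the chosen route by several steps.
- **Weak points:** the reactive species is a cation paired with the chiral anion, and the alkene offers the catalyst nothing to hold, so high facial selectivity is not assured. A stepwise addition through a dimethoxybenzylic cation would erode it further. The C4 methyl ether of A5 must then become the ketone of 12, either by benzylic oxidation beside the equally activated C2–H or by acid-mediated exchange through a C4 cation that can eliminate.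
- **Comparison:** step economy clearly favours this road. The chosen plan sets against it that each of its steps, including the stereo-defining reduction and the ring closure, belongs to a known reaction class for this substrate type, and that its C4 oxygen is masked as a silyl ether that leaves under fluoride.

Key step: step 6

Remark on the chemistry: the aldol of step 3 is not stereocontrolled, so the silyloxy carbon (C3 of the chain, later C4 of the chroman) is carried as both epimers until step 8 removes it. Names give it as RS and SMILES leave it open; the future C2 is S from step 5 onward.

## Route

Step 1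
Reactants: 1 4-bromo-2,6-dimethoxyphenol
Product: 2 2-(benzyloxy)-5-bromo-1,3-dimethoxybenzene
Conditions: BnBr, K2CO3, DMF, 60 °C
Reagents that add atoms: benzyl bromide, BrCc1ccccc1
Why: Williamson ether synthesis; the phenoxide of 1 displaces bromide from the benzylic halide by SN2, the flanking methoxy groups slow but do not prevent O-alkylation in DMF, and the aryl bromide is inert.

Step 2
Reactants: 2 2-(benzyloxy)-5-bromo-1,3-dimethoxybenzene
Product: 4 3-(benzyloxy)-6-bromo-2,4-dimethoxybenzaldehyde, via aryllithium 3 (not isolated)
Conditions: LiN(iPr)2, THF, −78 °C; DMF, −78 °C; then 1 M HCl
Reagents that add atoms: N,N-dimethylformamide, CN(C)C=O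
Why: Directed ortho-metalation; the C–H flanked by bromine and methoxy is the most acidic site and the two such sites of 2 are equivalent, so a single aryllithium 3 should form, persist at −78 °C without losing LiBr and be formylated by the formamide, as in the known lithiation of 3-bromoanisoles between the two substituents.

Step 3
Reactants: 4 3-(benzyloxy)-6-bromo-2,4-dimethoxybenzaldehyde; 5 3',4'-dimethoxyacetophenone
Product: 7 rac-3-[3-(benzyloxy)-6-bromo-2,4-dimethoxyphenyl]-3-hydroxy-1-(3,4-dimethoxyphenyl)propan-1-one, via lithium enolate 6 (not isolated)
Conditions: 5, LiN(iPr)2, THF, −78 °C; then 4, −78 °C; AcOH, −78 °C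
Reagents that add atoms: none
Why: Directed aldol addition of a preformed lithium enolate to a non-enolisable aldehyde, so only the cross product can form; reaction and quench are kept at −78 °C because the adduct can revert or dehydrate on warming. The new carbinol centre is not controlled and 7 is racemic, which is harmless because this carbon becomes the C4 carbonyl.

Step 4
Reactants: 7 rac-3-[3-(benzyloxy)-6-bromo-2,4-dimethoxyphenyl]-3-hydroxy-1-(3,4-dimethoxyphenyl)propan-1-one
Product: 8 rac-3-[3-(benzyloxy)-6-bromo-2,4-dimethoxyphenyl]-3-[(tert-butyldimethylsilyl)oxy]-1-(3,4-dimethoxyphenyl)propan-1-one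
Conditions: TBSOTf, 2,6-lutidine, CH2Cl2, −78 → 0 °C
Reagents that add atoms: tert-butyldimethylsilyl trifluoromethanesulfonate, CC(C)(C)[Si](C)(C)OS(=O)(=O)C(F)(F)F
Why: Silylation of a hindered secondary benzylic alcohol with a silyl triflate and a non-nucleophilic pyridine base; at low temperature O-silylation should outrun enolisation and beta-elimination, and the ether blocks retro-aldol and dehydration in the following steps.

Step 5
Reactants: 8 rac-3-[3-(benzyloxy)-6-bromo-2,4-dimethoxyphenyl]-3-[(tert-butyldimethylsilyl)oxy]-1-(3,4-dimethoxyphenyl)propan-1-one
Product: 9 (1S,3RS)-3-[3-(benzyloxy)-6-bromo-2,4-dimethoxyphenyl]-3-[(tert-butyldimethylsilyl)oxy]-1-(3,4-dimethoxyphenyl)propan-1-ol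
Conditions: (R)-2-methyl-CBS-oxazaborolidine [(3aR)-1-methyl-3,3-diphenyltetrahydro-1H,3H-pyrrolo[1,2-c][1,3,2]oxazaborole] (10 mol%), BH3·SMe2, THF, −20 °C; MeOH quench
Reagents that add atoms: none
Why: Corey–Bakshi–Shibata reduction; the (R)-oxazaborolidine binds BH3 at nitrogen and the ketone at boron with the aryl group turned away, and hydride is delivered through a six-membered transition state to the Re face, giving the S carbinol (the mirror image of the R alcohol that the S catalyst gives with aryl alkyl ketones). The catalyst sets the centre in both enantiomers of racemic 8, so 9 should be the pair of epimers at the silyloxy carbon, each S at C1.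

Step 6
Reactants: 9 (1S,3RS)-3-[3-(benzyloxy)-6-bromo-2,4-dimethoxyphenyl]-3-[(tert-butyldimethylsilyl)oxy]-1-(3,4-dimethoxyphenyl)propan-1-ol
Product: 10 (2S,4RS)-6-(benzyloxy)-4-[(tert-butyldimethylsilyl)oxy]-2-(3,4-dimethoxyphenyl)-5,7-dimethoxychromane
Conditions: Pd(OAc)2 (5 mol%), rac-2-(di-tert-butylphosphino)-1,1'-binaphthyl (6 mol%), Cs2CO3, toluene, 70 °C
Reagents that add atoms: none
Why: Intramolecular Buchwald–Hartwig-type aryl etherification: Pd(OAc)2 is reduced in situ to zerovalent palladium, which inserts into the C8a–Br bond; the (S)-carbinol binds the divalent palladium centre, Cs2CO3 deprotonates it to a seven-membered aryl palladium alkoxide chelate, and C–O reductive elimination forms O1–C8a and regenerates the catalyst. The closest known reaction type is the cyclisation of secondary alcohols bearing a 2-bromoaryl group to chromans with bulky biaryl di-tert-butylphosphines, a class in which the carbinol configuration is retained. Ring C closes as a six-membered ring by contraction of that seven-membered palladacycle, with the C2 oxygen as the nucleophilic partner and C8a as the electrophilic one. No stereocentre is created: C2 keeps the S configuration from step 5 because no bond to it is made or broken, and C4 remains the epimer pair. The selectivity required is C–O reductive elimination over beta-hydride elimination of the C2–H from the palladium alkoxide; the bulky, electron-rich phosphine and the preorganised chelate are chosen to favour the former. The C4 oxygen is silylated and cannot bind palladium, the weak heterogeneous carbonate keeps free alkoxide low so the silyl group should stay in place, and the molecule has only one carbon–halogen bond.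

Step 7
Reactants: 10 (2S,4RS)-6-(benzyloxy)-4-[(tert-butyldimethylsilyl)oxy]-2-(3,4-dimethoxyphenyl)-5,7-dimethoxychromane
Product: 11 (2S,4RS)-6-(benzyloxy)-2-(3,4-dimethoxyphenyl)-5,7-dimethoxychroman-4-ol
Conditions: Bu4NF, THF, 0 °C → rt
Reagents that add atoms: none
Why: Fluoride-mediated silyl ether cleavage driven by the Si–F bond; the benzyl and methyl ethers and C2 are untouched, and with no carbonyl present the basic fluoride cannot open ring C.

Step 8
Reactants: 11 (2S,4RS)-6-(benzyloxy)-2-(3,4-dimethoxyphenyl)-5,7-dimethoxychroman-4-ol
Product: 12 (2S)-6-(benzyloxy)-2-(3,4-dimethoxyphenyl)-5,7-dimethoxychroman-4-one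
Conditions: Dess–Martin periodinane, NaHCO3, CH2Cl2, 0 °C → rt
Reagents that add atoms: none
Why: Dess–Martin oxidation of a secondary benzylic alcohol to the aryl ketone under buffered, non-basic conditions; both C4 epimers give the same ketone, the C6 oxygen is still protected against oxidation, and the absence of base keeps the beta-aryloxy ketone from opening and racemising at C2.

Step 9
Reactants: 12 (2S)-6-(benzyloxy)-2-(3,4-dimethoxyphenyl)-5,7-dimethoxychroman-4-one
Product: 13 (2S)-2-(3,4-dimethoxyphenyl)-6-hydroxy-5,7-dimethoxychroman-4-one
Conditions: H2 (1 atm), 10% Pd/C, EtOAc, rt
Reagents that add atoms: none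
Why: Catalytic hydrogenolysis of an aryl benzyl ether; at 1 atm and room temperature in a neutral solvent the aryl ketone and the cyclic benzylic C2–O1 ether should survive, and the neutral medium leaves C2 configurationally intact.

## Compound list

1 | 4-bromo-2,6-dimethoxyphenol | COc1cc(Br)cc(OC)c1O | starting material
2 | 2-(benzyloxy)-5-bromo-1,3-dimethoxybenzene | COc1cc(Br)cc(OC)c1OCc1ccccc1 | intermediate
3 | [3-(benzyloxy)-6-bromo-2,4-dimethoxyphenyl]lithium | [Li]c1c(Br)cc(OC)c(OCc2ccccc2)c1OC | intermediate (not isolated)
4 | 3-(benzyloxy)-6-bromo-2,4-dimethoxybenzaldehyde | O=Cc1c(Br)cc(OC)c(OCc2ccccc2)c1OC | intermediate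
5 | 3',4'-dimethoxyacetophenone | CC(=O)c1ccc(OC)c(OC)c1 | starting material
6 | lithium 1-(3,4-dimethoxyphenyl)ethen-1-olate | C=C(O[Li])c1ccc(OC)c(OC)c1 | intermediate (not isolated)
7 | rac-3-[3-(benzyloxy)-6-bromo-2,4-dimethoxyphenyl]-3-hydroxy-1-(3,4-dimethoxyphenyl)propan-1-one | COc1ccc(C(=O)CC(O)c2c(Br)cc(OC)c(OCc3ccccc3)c2OC)cc1OC | intermediate
8 | rac-3-[3-(benzyloxy)-6-bromo-2,4-dimethoxyphenyl]-3-[(tert-butyldimethylsilyl)oxy]-1-(3,4-dimethoxyphenyl)propan-1-one | COc1ccc(C(=O)CC(O[Si](C)(C)C(C)(C)C)c2c(Br)cc(OC)c(OCc3ccccc3)c2OC)cc1OC | intermediate
9 | (1S,3RS)-3-[3-(benzyloxy)-6-bromo-2,4-dimethoxyphenyl]-3-[(tert-butyldimethylsilyl)oxy]-1-(3,4-dimethoxyphenyl)propan-1-ol (both C3 epimers) | COc1ccc([C@@H](O)CC(O[Si](C)(C)C(C)(C)C)c2c(Br)cc(OC)c(OCc3ccccc3)c2OC)cc1OC | intermediate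
10 | (2S,4RS)-6-(benzyloxy)-4-[(tert-butyldimethylsilyl)oxy]-2-(3,4-dimethoxyphenyl)-5,7-dimethoxychromane (both C4 epimers) | COc1ccc([C@@H]2CC(O[Si](C)(C)C(C)(C)C)c3c(cc(OC)c(OCc4ccccc4)c3OC)O2)cc1OC | intermediate
11 | (2S,4RS)-6-(benzyloxy)-2-(3,4-dimethoxyphenyl)-5,7-dimethoxychroman-4-ol (both C4 epimers) | COc1ccc([C@@H]2CC(O)c3c(cc(OC)c(OCc4ccccc4)c3OC)O2)cc1OC | intermediate
12 | (2S)-6-(benzyloxy)-2-(3,4-dimethoxyphenyl)-5,7-dimethoxychroman-4-one | COc1ccc([C@@H]2CC(=O)c3c(cc(OC)c(OCc4ccccc4)c3OC)O2)cc1OC | intermediate
13 | (2S)-2-(3,4-dimethoxyphenyl)-6-hydroxy-5,7-dimethoxychroman-4-one | COc1ccc([C@@H]2CC(=O)c3c(cc(OC)c(O)c3OC)O2)cc1OC | target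

## Step count and least certain steps

Total steps: 9. Longest linear sequence: 9 steps (1 to 13); 5 enters at step 3.

**Step 6 (key step).**
- **What may go wrong:** beta-hydride elimination from the palladium alkoxide may outrun C–O reductive elimination. The aryl group on palladium is electron-rich (alkoxy para to C8a), which slows reductive elimination, and the C2–H is benzylic; the outcome would be oxidation of the carbinol with loss of bromine from the arene. A base-induced shift of the silyl group from the C4 oxygen to the C2 alkoxide would also stop the closure.
- **Fallback:** it sets out from 9, removes both failure paths and returns at 11, bypassing 10. The silyl ether is first cleaved with Bu4NF in THF to give the diol (1S,3RS)-3-[3-(benzyloxy)-6-bromo-2,4-dimethoxyphenyl]-1-(3,4-dimethoxyphenyl)propane-1,3-diol F1. An Ullmann-type copper-catalysed closure (CuI, 1,10-phenanthroline, Cs2CO3, toluene, 110 °C, under argon) should then form O1–C8a. Only the hydroxyl on the dimethoxyphenyl-bearing carbon can reach the bromide in a six-membered ring, since the other would have to close a four-membered ring. A copper alkoxide has no easy beta-hydride elimination path, and no silyl group is left to migrate.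

**Step 5.**
- **What may go wrong:** facial selectivity may be poor for one of the two enantiomers of 8 if the remote silyloxy centre is mismatched with the catalyst. Uncatalysed borane reduction of the slowly reacting, electron-rich aryl ketone may also compete. Both lower the enantiomeric purity at the future C2, because the two epimers converge in step 8.
- **Fallback:** it sets out from 8 and returns at 9. Noyori asymmetric transfer hydrogenation with RuCl[(S,S)-TsDPEN](p-cymene) in HCO2H/Et3N delivers hydride by an outer-sphere metal–ligand pathway with no free borane background, and the S,S catalyst gives the S carbinol from aryl alkyl ketones. No new compound is involved.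

**Step 3.**
- **What may go wrong:** the hindered, electron-rich aldehyde may add sluggishly, and the lithium aldolate may revert on warming or dehydrate toward the chalcone during work-up.
- **Fallback:** it sets out from 5 and returns at 7. Silylation (Me3SiOTf, Et3N, CH2Cl2, 0 °C) gives the enol ether {[1-(3,4-dimethoxyphenyl)ethenyl]oxy}trimethylsilane F2. This adds to 4 under BF3·OEt2 in CH2Cl2 at −78 °C in a Mukaiyama aldol, where Lewis acid activation of the aldehyde replaces the reversible aldolate equilibrium.

**Step 2.**
- **What may go wrong:** the ortho-bromo aryllithium may lose LiBr to an aryne if the temperature rises, or bromine may scramble between lithiated and unlithiated arene, so the aldehyde would form with low conversion or as a mixture.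
- **Fallback:** it sets out from 2 and returns at 4. Rieche formylation (Cl2CHOMe, TiCl4, CH2Cl2, −78 → 0 °C) reaches the same position by electrophilic aromatic substitution, ortho and para to the two methoxy groups, with no carbanion involved. No new compound is involved.

## Further compounds

F1 | step 6 | (1S,3RS)-3-[3-(benzyloxy)-6-bromo-2,4-dimethoxyphenyl]-1-(3,4-dimethoxyphenyl)propane-1,3-diol | COc1ccc([C@@H](O)CC(O)c2c(Br)cc(OC)c(OCc3ccccc3)c2OC)cc1OC
F0 | step 5 | none | none
F2 | step 3 | {[1-(3,4-dimethoxyphenyl)ethenyl]oxy}trimethylsilane | C=C(O[Si](C)(C)C)c1ccc(OC)c(OC)c1
F0 | step 2 | none | none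
A1 | alternative 1 | (2S)-6-(benzyloxy)-2-(3,4-dimethoxyphenyl)-5,7-dihydroxychroman-4-one | COc1ccc([C@@H]2CC(=O)c3c(cc(O)c(OCc4ccccc4)c3O)O2)cc1OC
A2 | alternative 1 | methyl 2-(benzyloxy)-4-[(2S)-2-(3,4-dimethoxyphenyl)-4-oxo-3,4-dihydro-2H-pyran-6-yl]-3-oxobutanoate | COC(=O)C(OCc1ccccc1)C(=O)CC1=CC(=O)C[C@@H](c2ccc(OC)c(OC)c2)O1
A3 | alternative 2 | (2S)-6-(benzyloxy)-2-(3,4-dimethoxyphenyl)-5,7-dimethoxy-2H-chromene | COc1ccc([C@@H]2C=Cc3c(cc(OC)c(OCc4ccccc4)c3OC)O2)cc1OC
A4 | alternative 2 | 2-(benzyloxy)-5-{[(1S)-1-(3,4-dimethoxyphenyl)prop-2-en-1-yl]oxy}-4-ethenyl-1,3-dimethoxybenzene | C=C[C@H](Oc1cc(OC)c(OCc2ccccc2)c(OC)c1C=C)c1ccc(OC)c(OC)c1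
A5 | alternative 3 | (2S,4S)-6-(benzyloxy)-2-(3,4-dimethoxyphenyl)-4,5,7-trimethoxychromane | COc1ccc([C@@H]2C[C@H](OC)c3c(cc(OC)c(OCc4ccccc4)c3OC)O2)cc1OC
A6 | alternative 3 | 3-(benzyloxy)-6-hydroxy-2,4-dimethoxybenzaldehyde | O=Cc1c(O)cc(OC)c(OCc2ccccc2)c1OC
A7 | alternative 3 | 4-ethenyl-1,2-dimethoxybenzene (3,4-dimethoxystyrene) | C=Cc1ccc(OC)c(OC)c1
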